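The leftover right-handed substrate drifts from 51% to 49% in the summer run, so in this kinetic resolution the excess we want follows the left-handed leftover.

| flask | left-handed substrate | right-handed substrate | partner | precatalyst | remark | time |
|---|---|---|---|---|---|---|
| summer | 0.40 M | 0.40 M | 0.80 M (fed, over 2.0 h) | 6.7 mM | run made earlier; the fed solution adds 0.25 times the starting volume |  |
| autumn | 0.40 M | 0.40 M | 0.80 M (fed, over 2.0 h) | 15 mM | run made earlier; the fed solution adds 0.25 times the starting volume |  |
| oak | 0.40 M | 0.40 M | 0.800 M (fed, over 2.0 h) | 10 mM | the fed solution adds 0.25 times the starting volume | 40 h |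
| elm | 0.40 M | 0.40 M | 0.800 M (fed, over 2.0 h) | 10 mM | the fed solution adds 0.25 times the starting volume | 10 h |

| run | time / h | right-handed substrate / % | left-handed substrate / % | left-handed product / % |
|---|---|---|---|---|
| summer | 10.0 | 51 | 34 | 17 |
| summer | 20.0 | 50 | 24 | 28 |
| summer | 30.0 | 50 | 21 | 33 |
| summer | 40.0 | 49 | 16 | 32 |
| autumn | 10.0 | 51 | 24 | 27 |
| autumn | 20.0 | 50 | 16 | 35 |
| autumn | 30.0 | 51 | 9 | 42 |
| autumn | 40.0 | 46 | 8 | 42 |

(standard deviation of a reading: 1.5 percentage points)

- free catalyst is single-handed; left-handed substrate and right-handed substrate are mirror images of each other, charged as a racemate, each of them at the stated concentration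
- charges are per starting volume, the dose included; the dosed solution carries all of it
- an excess is the difference of the two amounts in percent of their sum
- an excess is below zero if the other one leads

1. which of the two ends with the higher excess of right-handed substrate over left-handed substrate among what is left of the two ("neither" if they lie within 2 percentage points) (oak / elm / neither)
2. excess of right-handed substrate over left-handed substrate among what is left of the two at the end, oak
3. excess of right-handed substrate over left-handed substrate among what is left of the two at the end, elm

Oak and elm differ from the earlier runs in precatalyst and time, so we fold the two together. The autumn run at 10.0 h has had 150 mM·h of c(precatalyst) times time, our catalyst dose.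

Now we read the tables against each other. The summer run at 20.0 h has had 134 mM·h and holds 24% of left-handed substrate, and the autumn run at 10.0 h holds 24%. The summer run at 40.0 h has had 268 mM·h and holds 16%, and the autumn run at 20.0 h, with 300 mM·h, holds 16%. So the two runs share one curve within the scatter.

Along it, twice the dose takes 10 percentage points in the summer run, then 8 points and 8 points in the autumn run. The steps are nearly even per doubling of the dose, so we interpolate in the logarithm of the dose.

Elm has 100 mM·h, between the first two summer rows, which gives 28.2% left-handed. Oak has 400 mM·h, between the autumn rows at 20.0 h and 30.0 h, which gives 11.0%. With right-handed at 50%, we reckon 63.8% for oak and 27.8% for elm.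

The forecast says oak, with 63% and 26%. It takes elm at “about 90 allowing for the feed period”, and its elm excess lies below ours.

The flasks give oak, with 61.2% for oak and 27.0% for elm, so the forecast holds.

    partner + free catalyst + left-handed substrate → free catalyst + left-handed product (k = 30.0 M⁻² h⁻¹)
    partner + free catalyst + right-handed substrate → free catalyst + right-handed product (k = 0.700 M⁻² h⁻¹)
    2 free catalyst ⇌ resting dimer (K = 170 M⁻¹, k = 14.0 M⁻¹ h⁻¹)
    partner + precatalyst → free catalyst + spent reagent (k = 0.690 M⁻¹ h⁻¹)
    free catalyst → spent catalyst (k = 0.0440 h⁻¹)

Oak holds 11.6% of left-handed substrate against our 11.0%, and elm holds 28.4% against our 28.2%. The oak excess moves 5 points with partner alone at 0.725 M or 0.881 M. Elm left until 15 h has a dose of 150 mM·h, the same as the 150 mM·h of the autumn run at 10.0 h, whose readings give an excess of 36.0%. That elm flask gives 36.6%.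

All runs were generated by integration with constants of no real substance; scatter was added.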